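## Analysis of the target

Compound 19 is a 2,3-dihydro-1-benzofuran: ring A is the benzene ring C3a–C7a and ring B is the dihydrofuran O1–C2–C3–C3a–C7a. It carries a 3,4-dimethoxyphenyl group (ring C) at C2, a hydroxymethyl group at C3, a free phenol at C7 and an (E)-propenoic acid at C5. The two stereocentres are contiguous, (2R,3S), with the aryl group and the CH2OH arm trans on ring B.

The O1–C2 bond is a secondary benzyl aryl ether activated by the para methoxy group of ring C, so it ionises under strong protic or Lewis acid. The cinnamic acid double bond rules out hydrogenolysis. The two methyl ethers of ring C must survive while O7 ends free, so O7 needs a mask different from methyl from the outset.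

The difficulty is to set C2 and C3 in absolute and relative sense on a ring whose C2 centre can epimerise through the benzylic cation, while carrying the 5,7-pattern of ring A through ring formation.

The plan rests on the three-carbon unit C2–C3–CH2OH. It bears oxygen at both ends (O1 on C2, the hydroxyl on the exocyclic carbon) and only the bond to ring A on its middle carbon. This is the pattern left when a cyclopropane is opened between C2 and the exocyclic carbon by an oxygen nucleophile at one end and an electrophile at the other. Ring A already holds that nucleophile, the O1 phenol, ortho to C3.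

## Retrosynthetic reasoning

**19 from 17 (O7 unmasking).** The last cut is the O7–CH2 bond of a methoxymethyl acetal. A benzyl ether at O7 was rejected: hydrogenolysis would reduce the alkene, and a boron halide strong enough to cleave it would also attack O1–C2, which is a more electron-rich benzyl aryl ether than the protecting group. An acetal can be activated selectively at its own oxygen by a buffered silyl triflate, leaving O1–C2 and the methyl ethers alone.

**17 from 15 and 16 (C5–vinyl bond).** The acrylic acid side chain is cut at the aryl–vinyl bond and formed by a Heck coupling of the C5 bromide with acrylic acid 16, so no ester has to be hydrolysed later. The bromine comes from starting material 1 and also blocks the position para to the phenol in the key step.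

**15 from 12 (C–O of the CH2OH group).** The primary alcohol is traced to a primary C–Hg bond, converted by borohydride under oxygen. The carbon skeleton and both stereocentres are already complete in 12.

**12 from 11 (key disconnection).** The O1–C2 and CH2–Hg bonds are cut and C2 is joined to the exocyclic carbon, giving trans cyclopropane 11 with the free phenol ortho to the ring. This is the right place to cut because one event then builds ring B, sets C2 and places a functionalised carbon on C3. The trans geometry of the cyclopropane fixes the relative configuration, and its C3 carbon carries the absolute configuration. The forward reaction must break only the C2–CH2 bond, put mercury on the CH2 carbon and deliver the phenol oxygen to C2 on the face opposite the departing carbon.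

**11 from 10, and 10 from 7 and 8 (the cyclopropane).** After unmasking the phenol, the two ring bonds to the future C3 are cut. This gives an aryl carbene equivalent, the tosylhydrazone 7 reacting through diazo compound 9, and commercial styrene 8. One catalytic asymmetric cyclopropanation then sets both stereocentres. The aldehyde carbon becomes C3, and the styrene carbons become C2 and the CH2OH carbon. The phenol is masked as a silyl ether for this step. A free phenoxide would divert the carbene, and an O-alkyl mask with hydrogen on the carbon bound to oxygen would allow a 1,5-hydrogen shift to the carbene radical.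

**7 from 5 and 6; 5 from 4; 4 from 2; 2 from 1 (ring A building block).** The hydrazone comes from aldehyde 5 and hydrazide 6, and 5 by silylation of phenol 4. The acetal of 4 is placed on the oxygen remote from the formyl group through the dianion 3 of catechol 2. Catechol 2 comes from commercial 1 by cleavage of its methyl ether. The methyl group has to go at the start because it could not later be told apart from the two methyl ethers of ring C.

## Alternatives that were turned down

**Alternative 1: aryne ring closure with boron capture at C7.**
- Disconnection: the aryl C7a–O1 bond and the C7–O bond (as C7–B). 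
- Forward key step: in acyclic fluoroarene alcohol A2, excess alkyllithium forms the alkoxide and lithiates next to fluorine; loss of fluoride gives the C7a–C7 aryne, the alkoxide adds to C7a to close ring B, and the C7 aryllithium is trapped with a borate to give A1.
- For it: C2 and C3 are fixed in an open chain and the cyclisation touches neither, so C2 cannot epimerise. O7 arrives as boron, so no catechol differentiation is needed. On these two points it is stronger than the chosen route.
- Against it: A2, with two adjacent stereocentres, needs its own asymmetric C–C construction on a trisubstituted fluoroarene. Excess alkyllithium can also metalate ring C next to a methoxy group or the C2 benzylic position. After the key step, C–B oxidation, acetal hydrolysis, olefination and desilylation remain.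
- Comparison: the chosen route sets both centres in one catalytic step from commercial fragments, uses mild reagents and has a shorter sequence.

**Alternative 2: ruthenium (2+2+2) construction of ring A.**
- Disconnection: three bonds of ring A (C3a–C7a, C4–C5, C6–C7). 
- Forward key step: Cp*RuCl(cod) (divalent ruthenium) joins the silyl-capped alkynyl ether diyne A4 with enynoate A5 to give A3, closing rings A and B together.
- For it: it is convergent, the acrylate is in place without an aryl halide or a Heck step, and O7 is latent as silicon. In convergence it is stronger than the chosen route.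
- Against it: A4 is an alkynyl ether of an electron-rich secondary benzylic alcohol, prone to sigmatropic rearrangement and to acid. Making A4 as one stereoisomer takes many steps. The acrylate must end meta to silicon (C5, not C6). The alkene of A5 can engage the ruthenacycle. The later peroxide oxidation of the C–Si bond endangers the enoate.
- Comparison: the chosen route offers robust intermediates and a regiochemistry of ring A that is fixed by the starting material.

**Alternative 3: dearomative cyclopropanation of a benzofuran, then arylation at C2.**
- Disconnection: the C2–aryl bond and the C3–CH2 bond. 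
- Forward key step: CuOTf (monovalent copper) with a tert-butyl bis(oxazoline) ligand turns diazo ester A8 into a carbene that adds across C2=C3 of benzofuran A7 to give exo cyclopropane A6. The donor–acceptor ring is then opened at C2 by an arene nucleophile that delivers ring C trans to the C3 arm.
- For it: the asymmetric step runs on a flat, simple substrate and ring C enters late. It is stronger in modularity.
- Against it: after opening, C3 carries CH2–CO2Et, one carbon more than the target needs, so the ester carbon must be excised by decarboxylative oxygenation. Dearomatisation competes with carbene dimerisation. The benzyl ether meets the same late deprotection problem described above.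
- Comparison: in the chosen route every carbon of the cyclopropane ends in the target and no carbon is removed.

Key step: step 7

## Route

Assumption: both antipodes of the D2-symmetric chiral amidoporphyrin ligand are available, so the cobalt catalyst is used in the antipode that delivers the (1S,2S) cyclopropane; the sense of induction is to be confirmed on compound 10.

Step 1
Reactants: 1 5-bromo-2-hydroxy-3-methoxybenzaldehyde
Product: 2 5-bromo-2,3-dihydroxybenzaldehyde
Conditions: BBr3 (2.5 equiv), CH2Cl2, −78 °C to 0 °C; H2O
Reagents that add atoms: none
Why: Lewis-acid cleavage of an aryl methyl ether: boron binds the ether oxygen and bromide removes the methyl group. The aldehyde and the aryl bromide are inert at this temperature.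

Step 2
Reactants: 2 5-bromo-2,3-dihydroxybenzaldehyde
Product: 4 5-bromo-2-hydroxy-3-(methoxymethoxy)benzaldehyde, via disodium catecholate 3 (not isolated)
Conditions: NaH (2.2 equiv), DMSO, 20 °C; MeOCH2Cl (1.0 equiv), 20 °C; aq. NH4Cl
Reagents that add atoms: chloromethyl methyl ether, COCCl
Why: Williamson-type O-alkylation of the catechol dianion. The oxide ortho to the formyl group is delocalised into the carbonyl and held by sodium, so the remote oxide is the more nucleophilic and takes the single equivalent of electrophile.

Step 3
Reactants: 4 5-bromo-2-hydroxy-3-(methoxymethoxy)benzaldehyde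
Product: 5 5-bromo-2-[(tert-butyldimethylsilyl)oxy]-3-(methoxymethoxy)benzaldehyde
Conditions: TBSCl (1.3 equiv), imidazole (2.5 equiv), DMF, 20 °C
Reagents that add atoms: tert-butyldimethylsilyl chloride, CC(C)(C)[Si](C)(C)Cl
Why: Imidazole-promoted O-silylation of the phenol. The mask carries no hydrogen on the atom bound to oxygen, which is what the carbene step needs.

Step 4
Reactants: 5 5-bromo-2-[(tert-butyldimethylsilyl)oxy]-3-(methoxymethoxy)benzaldehyde; 6 p-toluenesulfonyl hydrazide
Product: 7 N'-[(E)-{5-bromo-2-[(tert-butyldimethylsilyl)oxy]-3-(methoxymethoxy)phenyl}methylidene]-4-methylbenzenesulfonohydrazide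
Conditions: MeOH, 20 °C
Reagents that add atoms: none
Why: Condensation of the aldehyde with the sulfonyl hydrazide to the N-tosylhydrazone. The medium is neutral, so the silyl ether and the acetal persist.

Step 5
Reactants: 7 N'-[(E)-{5-bromo-2-[(tert-butyldimethylsilyl)oxy]-3-(methoxymethoxy)phenyl}methylidene]-4-methylbenzenesulfonohydrazide; 8 3,4-dimethoxystyrene
Product: 10 tert-butyl{4-bromo-2-[(1S,2S)-2-(3,4-dimethoxyphenyl)cyclopropyl]-6-(methoxymethoxy)phenoxy}dimethylsilane (trans), via aryldiazomethane 9 (not isolated)
Conditions: [Co(Por*)] (2 mol %; Por* = D2-symmetric chiral amidoporphyrin, divalent cobalt), Cs2CO3 (2 equiv), 8 (1.5 equiv), toluene, 40 °C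
Reagents that add atoms: none
Why: Bamford–Stevens loss of sulfinate from the hydrazone anion gives diazo compound 9, which the divalent cobalt metalloradical turns into a trivalent cobalt carbene radical; this adds to the terminal carbon of styrene 8 and the benzylic radical closes 3-exo-tet with release of the catalyst (metalloradical cyclopropanation), a stepwise path that favours the trans ring. The chiral cavity of the porphyrin selects the faces of both partners and so sets the two stereocentres as (1S,2S) in one event. The silyl mask cannot undergo the 1,5-hydrogen shift that an ortho alkoxy group would allow, and the aprotic medium keeps the aryl silyl ether intact.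

Step 6
Reactants: 10 tert-butyl{4-bromo-2-[(1S,2S)-2-(3,4-dimethoxyphenyl)cyclopropyl]-6-(methoxymethoxy)phenoxy}dimethylsilane
Product: 11 4-bromo-2-[(1S,2S)-2-(3,4-dimethoxyphenyl)cyclopropyl]-6-(methoxymethoxy)phenol (trans)
Conditions: Bu4NF (1.1 equiv), THF, 0 °C; aq. NH4Cl
Reagents that add atoms: none
Why: Fluoride cleavage of the aryl silyl ether. The acetal, the aryl bromide and the cyclopropane do not react with fluoride, and the stereocentres are untouched.

Step 7
Reactants: 11 4-bromo-2-[(1S,2S)-2-(3,4-dimethoxyphenyl)cyclopropyl]-6-(methoxymethoxy)phenol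
Product: 12 acetato{[(2R,3R)-5-bromo-2-(3,4-dimethoxyphenyl)-7-(methoxymethoxy)-2,3-dihydro-1-benzofuran-3-yl]methyl}mercury (trans)
Conditions: Hg(OAc)2 (1.05 equiv), THF, 20 °C, dark
Reagents that add atoms: mercury diacetate, CC(=O)O[Hg]OC(C)=O
Why: Proposed new method: divalent mercury attacks the unsubstituted CH2 corner of the cyclopropane, the bond from that carbon to the carbon bearing ring C lengthens as positive charge builds at the benzylic position para to a methoxy group, and the ortho phenol oxygen captures that carbon, so that O1–C2 and CH2–Hg form while the C2–CH2 ring bond breaks. The closest known reaction types are the solvomercuration of arylcyclopropanes (nucleophile at the benzylic carbon, mercury at the least substituted carbon) and the mercury-mediated opening of cyclopropanes by an internal hydroxyl or carbonyl oxygen, which goes with inversion at the carbon attacked. Ring B closes in a formally 5-exo-tet mode, since the departing CH2 lies outside the new ring, but because that carbon stays bonded to C3 the oxygen cannot reach the in-line position while the three-membered ring is intact, so the transition state has to be loose and cation-like, which the 4-methoxy group of ring C permits. C3 is a spectator and keeps the configuration of the cyclopropane carbon (its descriptor in 12 reads R only because CH2Hg outranks C2). C2 is the one new stereocentre: oxygen enters opposite the departing CH2, the (S) cyclopropane carbon becomes (R), and ring C ends trans to the CH2Hg arm. A fully ionised benzylic cation would close to the same trans isomer, because ring C avoids the C3 substituent. The step needs cleavage of C2–CH2 rather than C3–CH2 or C2–C3: mercury goes to the only unsubstituted carbon, and of the two benzylic carbons the one on ring C is the better cation site and the only one the phenol can reach in a five-membered ring, while ring A carries bromine and an acetal oxygen meta to the cyclopropane. Mercuration of ring A is excluded because both ortho positions and the para position of the phenol are substituted, and the non-nucleophilic solvent leaves acetate as the only outside competitor for C2.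

Step 8
Reactants: 12 acetato{[(2R,3R)-5-bromo-2-(3,4-dimethoxyphenyl)-7-(methoxymethoxy)-2,3-dihydro-1-benzofuran-3-yl]methyl}mercury
Product: 15 [(2R,3S)-5-bromo-2-(3,4-dimethoxyphenyl)-7-(methoxymethoxy)-2,3-dihydro-1-benzofuran-3-yl]methanol, via alkylmercury hydride 13 (not isolated), via hydroperoxide 14 (not isolated)
Conditions: NaBH4 (2 equiv), O2 (stream), DMF, 0 °C to 20 °C
Reagents that add atoms: dioxygen, O=O
Why: Oxidative demercuration: borohydride gives the alkylmercury hydride 13, which loses mercury to a primary radical; dioxygen traps it faster than a 1,2-aryl shift or hydrogen transfer can occur, and hydroperoxide 14 is reduced in the flask to the alcohol. The radical sits on the exocyclic CH2, so neither stereocentre is involved (the C3 descriptor returns to S because CH2OH ranks below C2).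

Step 9
Reactants: 15 [(2R,3S)-5-bromo-2-(3,4-dimethoxyphenyl)-7-(methoxymethoxy)-2,3-dihydro-1-benzofuran-3-yl]methanol; 16 acrylic acid
Product: 17 (2E)-3-[(2R,3S)-2-(3,4-dimethoxyphenyl)-3-(hydroxymethyl)-7-(methoxymethoxy)-2,3-dihydro-1-benzofuran-5-yl]prop-2-enoic acid
Conditions: Pd(OAc)2 (5 mol %), P(o-tol)3 (15 mol %), Et3N (4 equiv), 16 (2 equiv), DMF, 100 °C; dilute aq. citric acid
Reagents that add atoms: none
Why: Mizoroki–Heck reaction: zerovalent palladium inserts into the C5–Br bond, and syn carbopalladation at the terminal carbon of the acrylate followed by syn β-hydride elimination gives the E alkene. The primary alcohol, the acetal and both stereocentres are inert to the amine base.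

Step 10
Reactants: 17 (2E)-3-[(2R,3S)-2-(3,4-dimethoxyphenyl)-3-(hydroxymethyl)-7-(methoxymethoxy)-2,3-dihydro-1-benzofuran-5-yl]prop-2-enoic acid
Product: 19 (2E)-3-[(2R,3S)-2-(3,4-dimethoxyphenyl)-7-hydroxy-3-(hydroxymethyl)-2,3-dihydro-1-benzofuran-5-yl]prop-2-enoic acid, via tris(trimethylsilyl) derivative 18 (not isolated)
Conditions: Me3SiOTf (5 equiv), 2,2'-bipyridyl (7 equiv), CH2Cl2, 0 °C to 20 °C; then H2O, THF, dilute citric acid, 20 °C
Reagents that add atoms: none
Why: Chemoselective cleavage of an aryl methoxymethyl ether: the silyl triflate, tempered by the bipyridine, activates only the acetal oxygen and converts the acetal into the aryl silyl ether, while the acid and the alcohol are silylated in passing; water then removes all three silyl groups. The medium should be too mild to ionise the O1–C2 benzylic ether or to cleave the aryl methyl ethers.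

## Compound list

1 | 5-bromo-2-hydroxy-3-methoxybenzaldehyde | COc1cc(Br)cc(C=O)c1O | starting material
2 | 5-bromo-2,3-dihydroxybenzaldehyde | O=Cc1cc(Br)cc(O)c1O | intermediate
3 | disodium 5-bromo-3-formylbenzene-1,2-diolate | O=Cc1cc(Br)cc([O-])c1[O-].[Na+].[Na+] | intermediate (not isolated)
4 | 5-bromo-2-hydroxy-3-(methoxymethoxy)benzaldehyde | COCOc1cc(Br)cc(C=O)c1O | intermediate
5 | 5-bromo-2-[(tert-butyldimethylsilyl)oxy]-3-(methoxymethoxy)benzaldehyde | COCOc1cc(Br)cc(C=O)c1O[Si](C)(C)C(C)(C)C | intermediate
6 | p-toluenesulfonyl hydrazide | Cc1ccc(S(=O)(=O)NN)cc1 | starting material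
7 | N'-[(E)-{5-bromo-2-[(tert-butyldimethylsilyl)oxy]-3-(methoxymethoxy)phenyl}methylidene]-4-methylbenzenesulfonohydrazide | COCOc1cc(Br)cc(/C=N/NS(=O)(=O)c2ccc(C)cc2)c1O[Si](C)(C)C(C)(C)C | intermediate
8 | 3,4-dimethoxystyrene | C=Cc1ccc(OC)c(OC)c1 | starting material
9 | tert-butyl[4-bromo-2-(diazomethyl)-6-(methoxymethoxy)phenoxy]dimethylsilane | COCOc1cc(Br)cc(C=[N+]=[N-])c1O[Si](C)(C)C(C)(C)C | intermediate (not isolated)
10 | tert-butyl{4-bromo-2-[(1S,2S)-2-(3,4-dimethoxyphenyl)cyclopropyl]-6-(methoxymethoxy)phenoxy}dimethylsilane | COc1ccc([C@H]2C[C@@H]2c2cc(Br)cc(OCOC)c2O[Si](C)(C)C(C)(C)C)cc1OC | intermediate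
11 | 4-bromo-2-[(1S,2S)-2-(3,4-dimethoxyphenyl)cyclopropyl]-6-(methoxymethoxy)phenol | COc1ccc([C@H]2C[C@@H]2c2cc(Br)cc(OCOC)c2O)cc1OC | intermediate
12 | acetato{[(2R,3R)-5-bromo-2-(3,4-dimethoxyphenyl)-7-(methoxymethoxy)-2,3-dihydro-1-benzofuran-3-yl]methyl}mercury | COc1ccc([C@@H]2Oc3c(OCOC)cc(Br)cc3[C@H]2C[Hg]OC(C)=O)cc1OC | intermediate
13 | {[(2R,3R)-5-bromo-2-(3,4-dimethoxyphenyl)-7-(methoxymethoxy)-2,3-dihydro-1-benzofuran-3-yl]methyl}mercury hydride | COc1ccc([C@@H]2Oc3c(OCOC)cc(Br)cc3[C@H]2C[HgH])cc1OC | intermediate (not isolated)
14 | (2R,3S)-5-bromo-2-(3,4-dimethoxyphenyl)-3-(hydroperoxymethyl)-7-(methoxymethoxy)-2,3-dihydro-1-benzofuran | COc1ccc([C@@H]2Oc3c(OCOC)cc(Br)cc3[C@H]2COO)cc1OC | intermediate (not isolated)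
15 | [(2R,3S)-5-bromo-2-(3,4-dimethoxyphenyl)-7-(methoxymethoxy)-2,3-dihydro-1-benzofuran-3-yl]methanol | COc1ccc([C@@H]2Oc3c(OCOC)cc(Br)cc3[C@H]2CO)cc1OC | intermediate
16 | acrylic acid | C=CC(=O)O | starting material
17 | (2E)-3-[(2R,3S)-2-(3,4-dimethoxyphenyl)-3-(hydroxymethyl)-7-(methoxymethoxy)-2,3-dihydro-1-benzofuran-5-yl]prop-2-enoic acid | COc1ccc([C@@H]2Oc3c(OCOC)cc(/C=C/C(=O)O)cc3[C@H]2CO)cc1OC | intermediate
18 | trimethylsilyl (2E)-3-[(2R,3S)-2-(3,4-dimethoxyphenyl)-7-[(trimethylsilyl)oxy]-3-{[(trimethylsilyl)oxy]methyl}-2,3-dihydro-1-benzofuran-5-yl]prop-2-enoate | COc1ccc([C@@H]2Oc3c(O[Si](C)(C)C)cc(/C=C/C(=O)O[Si](C)(C)C)cc3[C@H]2CO[Si](C)(C)C)cc1OC | intermediate (not isolated)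
19 | (2E)-3-[(2R,3S)-2-(3,4-dimethoxyphenyl)-7-hydroxy-3-(hydroxymethyl)-2,3-dihydro-1-benzofuran-5-yl]prop-2-enoic acid | COc1ccc([C@@H]2Oc3c(O)cc(/C=C/C(=O)O)cc3[C@H]2CO)cc1OC | target

## Step count and risk

Total: 10 steps. Longest linear sequence: 10 steps, from 1 to 19; compounds 6, 8 and 16 are commercial and enter directly.

**Step 7 (key step).** The most likely failure is opening of the ring in the wrong sense or capture by the wrong nucleophile. Ionisation toward C3 is helped by the ortho oxygen of ring A. Acetate may also trap the C2 cation before the phenol arrives, because the phenol reaches its attack geometry only once the C2–CH2 bond is largely broken. Mercuration of ring C para to its 3-methoxy group is a further competing process.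

Fallback, by known chemistry, from 10 to 15: the ring opening and the ring closure are separated. Silyl ether 10 is treated with Hg(OAc)2 in acetic acid, the established acetoxymercuration of an arylcyclopropane. Here the twisted silyloxy group makes ring A the poorer cation stabiliser. The product is (1R,2R)-3-(acetatomercurio)-2-{5-bromo-2-[(tert-butyldimethylsilyl)oxy]-3-(methoxymethoxy)phenyl}-1-(3,4-dimethoxyphenyl)propyl acetate F1. NaBH4 under O2 in DMF converts it into (1R,2S)-2-{5-bromo-2-[(tert-butyldimethylsilyl)oxy]-3-(methoxymethoxy)phenyl}-1-(3,4-dimethoxyphenyl)-3-hydroxypropyl acetate F2. K2CO3 in methanol removes the acetate and the aryl silyl ether to give (1R,2S)-2-[5-bromo-2-hydroxy-3-(methoxymethoxy)phenyl]-1-(3,4-dimethoxyphenyl)propane-1,3-diol F3. A catalytic sulfonic acid in CH2Cl2 then ionises only the carbinol next to ring C, and the phenol closes ring B to the trans isomer 15 under steric control from C3. The configuration of the carbinol carbon therefore does not matter.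

**Step 5.** The most likely failure is slow carbene transfer or erosion of enantioselectivity, because the bulky ortho silyloxy group has to fit the chiral pocket; slow turnover also lets the diazo compound dimerise.

Fallback from 7 and 8 to 11: the cyclopropanation is run with achiral [Co(TPP)] (cobalt tetraphenylporphyrin, divalent cobalt) and Cs2CO3 in toluene. Its open coordination site tolerates the ortho group and gives the racemic trans cyclopropane silyl ether F4. Bu4NF gives the racemic trans phenol F5, which is resolved by preparative chromatography on a chiral stationary phase to give 11.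

**Step 8.** The most likely failure is hydrogen transfer to the primary radical (reduction to the 3-methyl compound) when oxygen supply lags behind the borohydride chain.

Fallback from 12 to 15: iododemercuration with I2 in CH2Cl2 gives (2R,3R)-5-bromo-2-(3,4-dimethoxyphenyl)-3-(iodomethyl)-7-(methoxymethoxy)-2,3-dihydro-1-benzofuran F6. Displacement with CsOAc in DMF gives [(2R,3S)-5-bromo-2-(3,4-dimethoxyphenyl)-7-(methoxymethoxy)-2,3-dihydro-1-benzofuran-3-yl]methyl acetate F7, and K2CO3 in methanol gives 15.

**Step 10.** The most likely failure is incomplete acetal cleavage, or opening of ring B by ionisation at C2 once the silyl triflate is present in excess on a substrate that also carries an acid and an alcohol.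

Fallback from 15 to 19: the order is changed so that the acetal is removed before the side chain is attached. Catalytic HCl in methanol at 40 °C exchanges the acetal of 15 and gives (2R,3S)-5-bromo-2-(3,4-dimethoxyphenyl)-3-(hydroxymethyl)-2,3-dihydro-1-benzofuran-7-ol F8. In this medium any opening at C2 is reversible and recloses to the trans ring. The Heck coupling of F8 with 16 under the conditions of step 9 then gives 19 directly.

## Further compounds

F1 | step 7 | (1R,2R)-3-(acetatomercurio)-2-{5-bromo-2-[(tert-butyldimethylsilyl)oxy]-3-(methoxymethoxy)phenyl}-1-(3,4-dimethoxyphenyl)propyl acetate | COc1ccc([C@H](OC(C)=O)[C@H](C[Hg]OC(C)=O)c2cc(Br)cc(OCOC)c2O[Si](C)(C)C(C)(C)C)cc1OC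
F2 | step 7 | (1R,2S)-2-{5-bromo-2-[(tert-butyldimethylsilyl)oxy]-3-(methoxymethoxy)phenyl}-1-(3,4-dimethoxyphenyl)-3-hydroxypropyl acetate | COc1ccc([C@H](OC(C)=O)[C@H](CO)c2cc(Br)cc(OCOC)c2O[Si](C)(C)C(C)(C)C)cc1OC
F3 | step 7 | (1R,2S)-2-[5-bromo-2-hydroxy-3-(methoxymethoxy)phenyl]-1-(3,4-dimethoxyphenyl)propane-1,3-diol | COc1ccc([C@H](O)[C@H](CO)c2cc(Br)cc(OCOC)c2O)cc1OC
F4 | step 5 | racemic trans tert-butyl{4-bromo-2-[2-(3,4-dimethoxyphenyl)cyclopropyl]-6-(methoxymethoxy)phenoxy}dimethylsilane, (1S,2S) and (1R,2R) | COc1ccc([C@H]2C[C@@H]2c2cc(Br)cc(OCOC)c2O[Si](C)(C)C(C)(C)C)cc1OC.COc1ccc([C@@H]2C[C@H]2c2cc(Br)cc(OCOC)c2O[Si](C)(C)C(C)(C)C)cc1OC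
F5 | step 5 | racemic trans 4-bromo-2-[2-(3,4-dimethoxyphenyl)cyclopropyl]-6-(methoxymethoxy)phenol, (1S,2S) and (1R,2R) | COc1ccc([C@H]2C[C@@H]2c2cc(Br)cc(OCOC)c2O)cc1OC.COc1ccc([C@@H]2C[C@H]2c2cc(Br)cc(OCOC)c2O)cc1OC
F6 | step 8 | (2R,3R)-5-bromo-2-(3,4-dimethoxyphenyl)-3-(iodomethyl)-7-(methoxymethoxy)-2,3-dihydro-1-benzofuran | COc1ccc([C@@H]2Oc3c(OCOC)cc(Br)cc3[C@H]2CI)cc1OC
F7 | step 8 | [(2R,3S)-5-bromo-2-(3,4-dimethoxyphenyl)-7-(methoxymethoxy)-2,3-dihydro-1-benzofuran-3-yl]methyl acetate | COc1ccc([C@@H]2Oc3c(OCOC)cc(Br)cc3[C@H]2COC(C)=O)cc1OC
F8 | step 10 | (2R,3S)-5-bromo-2-(3,4-dimethoxyphenyl)-3-(hydroxymethyl)-2,3-dihydro-1-benzofuran-7-ol | COc1ccc([C@@H]2Oc3c(O)cc(Br)cc3[C@H]2CO)cc1OC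
A1 | alternative 1 | tert-butyl{[(2R,3S)-2-(3,4-dimethoxyphenyl)-5-(1,3-dioxolan-2-yl)-7-(4,4,5,5-tetramethyl-1,3,2-dioxaborolan-2-yl)-2,3-dihydro-1-benzofuran-3-yl]methoxy}dimethylsilane | COc1ccc([C@@H]2Oc3c(B4OC(C)(C)C(C)(C)O4)cc(C4OCCO4)cc3[C@H]2CO[Si](C)(C)C(C)(C)C)cc1OC
A2 | alternative 1 | (1R,2S)-3-[(tert-butyldimethylsilyl)oxy]-1-(3,4-dimethoxyphenyl)-2-[5-(1,3-dioxolan-2-yl)-2-fluorophenyl]propan-1-ol | COc1ccc([C@H](O)[C@H](CO[Si](C)(C)C(C)(C)C)c2cc(C3OCCO3)ccc2F)cc1OC
A3 | alternative 2 | methyl (2E)-3-[(2R,3S)-7-(benzyldimethylsilyl)-3-{[(tert-butyldimethylsilyl)oxy]methyl}-2-(3,4-dimethoxyphenyl)-2,3-dihydro-1-benzofuran-5-yl]prop-2-enoate | COc1ccc([C@@H]2Oc3c([Si](C)(C)Cc4ccccc4)cc(/C=C/C(=O)OC)cc3[C@H]2CO[Si](C)(C)C(C)(C)C)cc1OC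
A4 | alternative 2 | benzyl({[(1R,2S)-2-{[(tert-butyldimethylsilyl)oxy]methyl}-1-(3,4-dimethoxyphenyl)but-3-yn-1-yl]oxy}ethynyl)dimethylsilane | COc1ccc([C@H](OC#C[Si](C)(C)Cc2ccccc2)[C@H](CO[Si](C)(C)C(C)(C)C)C#C)cc1OC
A5 | alternative 2 | methyl (2E)-pent-2-en-4-ynoate | C#C/C=C/C(=O)OC
A6 | alternative 3 | ethyl exo-3-(benzyloxy)-5-bromo-1a,6b-dihydro-1H-cyclopropa[b][1]benzofuran-1-carboxylate (configuration as in the SMILES) | CCOC(=O)[C@@H]1[C@H]2Oc3c(OCc4ccccc4)cc(Br)cc3[C@@H]12
A7 | alternative 3 | 7-(benzyloxy)-5-bromo-1-benzofuran | Brc1cc(OCc2ccccc2)c2occc2c1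
A8 | alternative 3 | ethyl diazoacetate | CCOC(=O)C=[N+]=[N-]
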